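**Retrosynthetic overview**

1. Numbering follows cyclohepta[b]furan-2-one (O1, C2=O, C3=CH2, C3a, C4, C5-OH, C6-CH3, C7, C8-O-acyl, C8a); the endgame installs the C8 isobutyrate, builds the C7 butenoyl group from a C7 CH2OH (oxidation, Nozaki–Hiyama–Kishi propenylation, allylic oxidation) and makes the C7/C8 trans-diol by epoxidation of a C7=C8 allylic alcohol and inverting hydrolysis at C7.
2. Key disconnection: O1–C8a and C3–C3a are cut together, so the complete α-methylene-γ-butyrolactone (ring A) comes from 2-bromoacrylic acid and a cyclohepta-1,3-diene (ring B) in one palladium-catalysed annulation.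
3. Enabling feature: ring A is cis-fused at C3a/C8a and C8a is flanked by the oxygen-bearing C8 and C7, so C3a=C8a–C8=C7 can be a 1,3-diene; its π-allyl intermediate (C8a–C8–C7) is trapped at C8a, and the surviving C7=C8 alkene lies exactly where the trans-diol is needed.
4. The diene comes from a cyclohept-2-enone through its linear dienyl triflate and a Stille hydroxymethylation; C5 and C6 come from an Evans syn-aldol.
5. Ring order: ring B first (ring-closing metathesis), ring A second (key step).

Key step: step 8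

Remark: "upper face" means the face of ring B that carries the C5 oxygen; the lactone, the C6 methyl and the C7 hydroxyl lie on the lower face.

**Step 1**
Reactants: 1 (4S)-4-benzyl-3-propanoyl-1,3-oxazolidin-2-one; 2 pent-4-enal
Product: 3 (4S)-4-benzyl-3-[(2S,3R)-3-hydroxy-2-methylhept-6-enoyl]-1,3-oxazolidin-2-one
Conditions: Bu2BOTf, iPr2NEt, CH2Cl2, −78 to 0 °C; then pH 7 buffer, MeOH, H2O2
Reagents that add atoms: none
Why: Evans syn-aldol reaction, in which the Z-boron enolate reacts through a closed chair transition state on the face away from the benzyl group and so sets the future C5 (carbinol) and C6 (methyl) in the syn relation that becomes trans on the seven-membered ring.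

**Step 2**
Reactants: 3 (4S)-4-benzyl-3-[(2S,3R)-3-hydroxy-2-methylhept-6-enoyl]-1,3-oxazolidin-2-one
Product: 4 (2S,3R)-3-hydroxy-N-methoxy-N,2-dimethylhept-6-enamide
Conditions: MeNH(OMe)·HCl, AlMe3, CH2Cl2, −15 °C to rt
Reagents that add atoms: N,O-dimethylhydroxylamine hydrochloride, CNOC.Cl
Why: Weinreb amide formation by aluminium-amide transamination of the imide, assisted by the free β-hydroxyl, should remove the auxiliary without touching either stereocentre.

**Step 3**
Reactants: 4 (2S,3R)-3-hydroxy-N-methoxy-N,2-dimethylhept-6-enamide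
Product: 5 (2S,3R)-3-{[tert-butyl(dimethyl)silyl]oxy}-N-methoxy-N,2-dimethylhept-6-enamide
Conditions: TBSOTf, 2,6-lutidine, CH2Cl2, 0 °C
Reagents that add atoms: tert-butyldimethylsilyl trifluoromethanesulfonate, CC(C)(C)[Si](C)(C)OS(=O)(=O)C(F)(F)F
Why: Standard silylation of a secondary alcohol gives a group that survives the organometallic, triflation and palladium steps and later screens the upper face of the diene.

**Step 4**
Reactants: 5 (2S,3R)-3-{[tert-butyl(dimethyl)silyl]oxy}-N-methoxy-N,2-dimethylhept-6-enamide; 6 vinylmagnesium bromide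
Product: 7 (4S,5R)-5-{[tert-butyl(dimethyl)silyl]oxy}-4-methylnona-1,8-dien-3-one
Conditions: THF, 0 °C; quench into cold 1 M HCl
Reagents that add atoms: none
Why: Weinreb ketone synthesis, in which the chelated tetrahedral intermediate prevents over-addition and the acidic quench keeps the liberated amine from adding to the new vinyl ketone.

**Step 5**
Reactants: 7 (4S,5R)-5-{[tert-butyl(dimethyl)silyl]oxy}-4-methylnona-1,8-dien-3-one
Product: 8 (6R,7S)-6-{[tert-butyl(dimethyl)silyl]oxy}-7-methylcyclohept-2-en-1-one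
Conditions: second-generation Grubbs catalyst (H2IMes)(PCy3)Cl2Ru=CHPh (5 mol %), CH2Cl2 (5 mM), 40 °C
Reagents that add atoms: none
Why: Ring-closing metathesis between the terminal alkene and the enone vinyl group closes ring B as a cyclohept-2-enone with loss of ethene and touches no stereocentre.

**Step 6**
Reactants: 8 (6R,7S)-6-{[tert-butyl(dimethyl)silyl]oxy}-7-methylcyclohept-2-en-1-one
Product: 9 (6R,7S)-6-{[tert-butyl(dimethyl)silyl]oxy}-7-methylcyclohepta-1,3-dien-1-yl trifluoromethanesulfonate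
Conditions: Tf2O, 2,6-di-tert-butyl-4-methylpyridine, CH2Cl2, 0 °C to rt
Reagents that add atoms: trifluoromethanesulfonic anhydride, O=S(=O)(OS(=O)(=O)C(F)(F)F)C(F)(F)F
Why: O-triflation of an enone with a hindered pyridine base gives the linearly conjugated dienyl triflate by loss of a proton from the γ-CH2 (the future C3a), the known outcome for enones that carry γ-hydrogens, and leaves the methyl-bearing α'-carbon untouched.

**Step 7**
Reactants: 9 (6R,7S)-6-{[tert-butyl(dimethyl)silyl]oxy}-7-methylcyclohepta-1,3-dien-1-yl trifluoromethanesulfonate; 10 (tributylstannyl)methanol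
Product: 11 [(6R,7R)-6-{[tert-butyl(dimethyl)silyl]oxy}-7-methylcyclohepta-1,3-dien-1-yl]methanol
Conditions: Pd(PPh3)4 (5 mol %), LiCl, 1,4-dioxane, 90 °C
Reagents that add atoms: none
Why: Stille coupling of an alkenyl triflate with the hydroxymethyl stannane (LiCl enables transmetalation of the triflate-derived palladium species) puts the one-carbon handle of the side chain on the future C7 and makes this diene terminus fully substituted.

**Step 8**
Reactants: 11 [(6R,7R)-6-{[tert-butyl(dimethyl)silyl]oxy}-7-methylcyclohepta-1,3-dien-1-yl]methanol; 12 2-bromoprop-2-enoic acid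
Product: 13 (3aS,5R,6R,8aS)-5-{[tert-butyl(dimethyl)silyl]oxy}-7-(hydroxymethyl)-6-methyl-3-methylidene-3,3a,4,5,6,8a-hexahydro-2H-cyclohepta[b]furan-2-one
Conditions: Pd(OAc)2 (10 mol %), PPh3 (20 mol %), Ag2CO3, DMF, 70 °C
Reagents that add atoms: none
Why: Oxidative addition of zerovalent palladium into the C–Br bond of 12 gives an α-carboxyvinylpalladium species that adds syn across the less substituted end of the diene (new C3–C3a bond at the unsubstituted terminus), and the resulting π-allylpalladium unit (C8a–C8–C7) is closed by its own carboxylate at C8a with release of zerovalent palladium, so O1–C8a and C3–C3a form in one catalytic cycle and the exocyclic methylene arrives intact. The closest known reaction type is the Larock heteroannulation of cyclic 1,3-dienes by aryl and vinylic halides that carry an OH, NHR or CO2H group, which gives cis-fused five-membered heterocycles. Ring A closes in a 5-exo sense on the allyl terminus C8a (the seven-membered alternative at the fully substituted C7 should not compete) by inner-sphere C–O bond formation on the palladium-bearing face, which Ag2CO3 favours by removing bromide; because the allylic lactone C–O bond can re-ionise under the conditions, any trans-fused material should funnel to the cis lactone. C3a is set by the face of carbopalladation: allylic 1,2-strain between the C7 CH2OH and the C6 methyl should hold the methyl pseudoaxial on the lower face and therefore the trans C5 silyloxy group pseudoaxial on the upper face, 1,3 to C3a, so the vinylpalladium should arrive from the lower face, anti to OTBS. C8a follows from C3a because palladium and the new C–C bond lie on the same face, which gives the cis ring fusion. The step needs regioselectivity (C3a, not C7, as the carbon-bearing terminus, secured by the substituent on C7), five-ring site selectivity in the closure, and facial selectivity (secured by the C5 silyl ether).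

**Step 9**
Reactants: 13 (3aS,5R,6R,8aS)-5-{[tert-butyl(dimethyl)silyl]oxy}-7-(hydroxymethyl)-6-methyl-3-methylidene-3,3a,4,5,6,8a-hexahydro-2H-cyclohepta[b]furan-2-one
Product: 14 (3aS,5R,6S,7S,8S,8aR)-5-{[tert-butyl(dimethyl)silyl]oxy}-7,8-epoxy-7-(hydroxymethyl)-6-methyl-3-methylideneoctahydro-2H-cyclohepta[b]furan-2-one (epoxide oxygen on the upper face)
Conditions: Ti(OiPr)4, L-(+)-diethyl tartrate, t-BuOOH, 4 Å molecular sieves, CH2Cl2, −20 °C
Reagents that add atoms: tert-butyl hydroperoxide, CC(C)(C)OO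
Why: Sharpless asymmetric epoxidation of the primary allylic alcohol, in the sense that converts (E)-hex-2-en-1-ol into its (2S,3S)-epoxide, should place oxygen on the C7=C8 face opposite to the lactone oxygen and the C6 methyl (also the sterically open face, so a matched case) and leaves the electron-poor methylene lactone alone.

**Step 10**
Reactants: 14 (3aS,5R,6S,7S,8S,8aR)-5-{[tert-butyl(dimethyl)silyl]oxy}-7,8-epoxy-7-(hydroxymethyl)-6-methyl-3-methylideneoctahydro-2H-cyclohepta[b]furan-2-one
Product: 15 (3aS,5R,6S,7R,8S,8aR)-5-{[tert-butyl(dimethyl)silyl]oxy}-7,8-dihydroxy-7-(hydroxymethyl)-6-methyl-3-methylideneoctahydro-2H-cyclohepta[b]furan-2-one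
Conditions: HClO4 (cat.), THF/H2O 4:1, 0 °C
Reagents that add atoms: water, O
Why: Acid-catalysed epoxide hydrolysis, in which water attacks the protonated epoxide at the tertiary C7 with inversion, should put the C7 hydroxyl on the lower face and leave the C8 oxygen on the upper face, which is the trans-diol of the target.

**Step 11**
Reactants: 15 (3aS,5R,6S,7R,8S,8aR)-5-{[tert-butyl(dimethyl)silyl]oxy}-7,8-dihydroxy-7-(hydroxymethyl)-6-methyl-3-methylideneoctahydro-2H-cyclohepta[b]furan-2-one
Product: 16 (3aS,5R,6S,7S,8S,8aR)-5-{[tert-butyl(dimethyl)silyl]oxy}-7,8-dihydroxy-6-methyl-3-methylidene-2-oxooctahydro-2H-cyclohepta[b]furan-7-carbaldehyde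
Conditions: Cu(MeCN)4OTf (5 mol %), 2,2'-bipyridine, TEMPO, N-methylimidazole, air, MeCN, rt
Reagents that add atoms: none
Why: Copper/nitroxyl aerobic alcohol oxidation is selective for primary over secondary and tertiary alcohols and stops at the aldehyde under neutral conditions.

**Step 12**
Reactants: 16 (3aS,5R,6S,7S,8S,8aR)-5-{[tert-butyl(dimethyl)silyl]oxy}-7,8-dihydroxy-6-methyl-3-methylidene-2-oxooctahydro-2H-cyclohepta[b]furan-7-carbaldehyde; 17 (E)-1-bromoprop-1-ene
Product: 18 (3aS,5R,6S,7R,8S,8aR)-5-{[tert-butyl(dimethyl)silyl]oxy}-7,8-dihydroxy-7-[(2E)-1-hydroxybut-2-en-1-yl]-6-methyl-3-methylideneoctahydro-2H-cyclohepta[b]furan-2-one (both carbinol epimers)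
Conditions: CrCl2 (6 equiv), NiCl2 (2 mol %), DMSO, rt
Reagents that add atoms: none
Why: Nozaki–Hiyama–Kishi reaction, whose non-basic alkenylchromium reagent adds only to the aldehyde, tolerates free hydroxyls, the lactone and the Michael acceptor, and retains the E geometry; the new carbinol centre is removed in step 13, so its configuration does not matter.

**Step 13**
Reactants: 18 (3aS,5R,6S,7R,8S,8aR)-5-{[tert-butyl(dimethyl)silyl]oxy}-7,8-dihydroxy-7-[(2E)-1-hydroxybut-2-en-1-yl]-6-methyl-3-methylideneoctahydro-2H-cyclohepta[b]furan-2-one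
Product: 19 (3aS,5R,6S,7S,8S,8aR)-7-[(2E)-but-2-enoyl]-5-{[tert-butyl(dimethyl)silyl]oxy}-7,8-dihydroxy-6-methyl-3-methylideneoctahydro-2H-cyclohepta[b]furan-2-one
Conditions: MnO2 (excess), CH2Cl2, rt
Reagents that add atoms: none
Why: MnO2 oxidises only the allylic secondary alcohol, so the C8 secondary and C7 tertiary hydroxyls should stay and the (E)-enone of the side chain is formed.

**Step 14**
Reactants: 19 (3aS,5R,6S,7S,8S,8aR)-7-[(2E)-but-2-enoyl]-5-{[tert-butyl(dimethyl)silyl]oxy}-7,8-dihydroxy-6-methyl-3-methylideneoctahydro-2H-cyclohepta[b]furan-2-one; 20 2-methylpropanoic anhydride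
Product: 21 (3aS,5R,6S,7S,8S,8aR)-7-[(2E)-but-2-enoyl]-5-{[tert-butyl(dimethyl)silyl]oxy}-7-hydroxy-6-methyl-3-methylidene-2-oxooctahydro-2H-cyclohepta[b]furan-8-yl 2-methylpropanoate
Conditions: DMAP (cat.), Et3N, CH2Cl2, 0 °C to rt
Reagents that add atoms: none
Why: DMAP-catalysed acylation should take the only free secondary hydroxyl (C8), because the tertiary α-ketol hydroxyl at C7 is too hindered and C5 is still silylated.

**Step 15**
Reactants: 21 (3aS,5R,6S,7S,8S,8aR)-7-[(2E)-but-2-enoyl]-5-{[tert-butyl(dimethyl)silyl]oxy}-7-hydroxy-6-methyl-3-methylidene-2-oxooctahydro-2H-cyclohepta[b]furan-8-yl 2-methylpropanoate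
Product: 22 (3aS,5R,6S,7S,8S,8aR)-7-[(2E)-but-2-enoyl]-5,7-dihydroxy-6-methyl-3-methylidene-2-oxooctahydro-2H-cyclohepta[b]furan-8-yl 2-methylpropanoate
Conditions: HF·pyridine, pyridine, THF, 0 °C to rt
Reagents that add atoms: none
Why: Buffered fluoride cleavage of the silyl ether is non-basic and non-nucleophilic toward carbon, so the methylene lactone, the enone, the ester and the α-ketol should survive.

**Compound list**

1 | (4S)-4-benzyl-3-propanoyl-1,3-oxazolidin-2-one | CCC(=O)N1[C@@H](Cc2ccccc2)COC1=O | starting material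
2 | pent-4-enal | C=CCCC=O | starting material
3 | (4S)-4-benzyl-3-[(2S,3R)-3-hydroxy-2-methylhept-6-enoyl]-1,3-oxazolidin-2-one | C=CCC[C@@H](O)[C@H](C)C(=O)N1[C@@H](Cc2ccccc2)COC1=O | intermediate
4 | (2S,3R)-3-hydroxy-N-methoxy-N,2-dimethylhept-6-enamide | C=CCC[C@@H](O)[C@H](C)C(=O)N(C)OC | intermediate
5 | (2S,3R)-3-{[tert-butyl(dimethyl)silyl]oxy}-N-methoxy-N,2-dimethylhept-6-enamide | C=CCC[C@@H](O[Si](C)(C)C(C)(C)C)[C@H](C)C(=O)N(C)OC | intermediate
6 | vinylmagnesium bromide | C=C[Mg]Br | starting material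
7 | (4S,5R)-5-{[tert-butyl(dimethyl)silyl]oxy}-4-methylnona-1,8-dien-3-one | C=CCC[C@@H](O[Si](C)(C)C(C)(C)C)[C@H](C)C(=O)C=C | intermediate
8 | (6R,7S)-6-{[tert-butyl(dimethyl)silyl]oxy}-7-methylcyclohept-2-en-1-one | C1C[C@@H](O[Si](C)(C)C(C)(C)C)[C@H](C)C(=O)C=C1 | intermediate
9 | (6R,7S)-6-{[tert-butyl(dimethyl)silyl]oxy}-7-methylcyclohepta-1,3-dien-1-yl trifluoromethanesulfonate | C1C[C@@H](O[Si](C)(C)C(C)(C)C)[C@H](C)C(OS(=O)(=O)C(F)(F)F)=CC=1 | intermediate
10 | (tributylstannyl)methanol | CCCC[Sn](CCCC)(CCCC)CO | starting material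
11 | [(6R,7R)-6-{[tert-butyl(dimethyl)silyl]oxy}-7-methylcyclohepta-1,3-dien-1-yl]methanol | C1C[C@@H](O[Si](C)(C)C(C)(C)C)[C@H](C)C(CO)=CC=1 | intermediate
12 | 2-bromoprop-2-enoic acid | C=C(Br)C(=O)O | starting material
13 | (3aS,5R,6R,8aS)-5-{[tert-butyl(dimethyl)silyl]oxy}-7-(hydroxymethyl)-6-methyl-3-methylidene-3,3a,4,5,6,8a-hexahydro-2H-cyclohepta[b]furan-2-one | C=C1C(=O)O[C@@H]2[C@H]1C[C@@H](O[Si](C)(C)C(C)(C)C)[C@H](C)C(CO)=C2 | intermediate
14 | (3aS,5R,6S,7S,8S,8aR)-5-{[tert-butyl(dimethyl)silyl]oxy}-7,8-epoxy-7-(hydroxymethyl)-6-methyl-3-methylideneoctahydro-2H-cyclohepta[b]furan-2-one | C=C1C(=O)O[C@@H]2[C@H]1C[C@@H](O[Si](C)(C)C(C)(C)C)[C@H](C)[C@]3(CO)[C@H]2O3 | intermediate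
15 | (3aS,5R,6S,7R,8S,8aR)-5-{[tert-butyl(dimethyl)silyl]oxy}-7,8-dihydroxy-7-(hydroxymethyl)-6-methyl-3-methylideneoctahydro-2H-cyclohepta[b]furan-2-one | C=C1C(=O)O[C@@H]2[C@H]1C[C@@H](O[Si](C)(C)C(C)(C)C)[C@H](C)[C@@](O)(CO)[C@H]2O | intermediate
16 | (3aS,5R,6S,7S,8S,8aR)-5-{[tert-butyl(dimethyl)silyl]oxy}-7,8-dihydroxy-6-methyl-3-methylidene-2-oxooctahydro-2H-cyclohepta[b]furan-7-carbaldehyde | C=C1C(=O)O[C@@H]2[C@H]1C[C@@H](O[Si](C)(C)C(C)(C)C)[C@H](C)[C@@](O)(C=O)[C@H]2O | intermediate
17 | (E)-1-bromoprop-1-ene | C/C=C/Br | starting material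
18 | (3aS,5R,6S,7R,8S,8aR)-5-{[tert-butyl(dimethyl)silyl]oxy}-7,8-dihydroxy-7-[(2E)-1-hydroxybut-2-en-1-yl]-6-methyl-3-methylideneoctahydro-2H-cyclohepta[b]furan-2-one (both carbinol epimers) | C=C1C(=O)O[C@@H]2[C@H]1C[C@@H](O[Si](C)(C)C(C)(C)C)[C@H](C)[C@@](O)(C(O)/C=C/C)[C@H]2O | intermediate
19 | (3aS,5R,6S,7S,8S,8aR)-7-[(2E)-but-2-enoyl]-5-{[tert-butyl(dimethyl)silyl]oxy}-7,8-dihydroxy-6-methyl-3-methylideneoctahydro-2H-cyclohepta[b]furan-2-one | C=C1C(=O)O[C@@H]2[C@H]1C[C@@H](O[Si](C)(C)C(C)(C)C)[C@H](C)[C@@](O)(C(=O)/C=C/C)[C@H]2O | intermediate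
20 | 2-methylpropanoic anhydride | CC(C)C(=O)OC(=O)C(C)C | starting material
21 | (3aS,5R,6S,7S,8S,8aR)-7-[(2E)-but-2-enoyl]-5-{[tert-butyl(dimethyl)silyl]oxy}-7-hydroxy-6-methyl-3-methylidene-2-oxooctahydro-2H-cyclohepta[b]furan-8-yl 2-methylpropanoate | C=C1C(=O)O[C@@H]2[C@H]1C[C@@H](O[Si](C)(C)C(C)(C)C)[C@H](C)[C@@](O)(C(=O)/C=C/C)[C@H]2OC(=O)C(C)C | intermediate
22 | (3aS,5R,6S,7S,8S,8aR)-7-[(2E)-but-2-enoyl]-5,7-dihydroxy-6-methyl-3-methylidene-2-oxooctahydro-2H-cyclohepta[b]furan-8-yl 2-methylpropanoate | C=C1C(=O)O[C@@H]2[C@H]1C[C@@H](O)[C@H](C)[C@@](O)(C(=O)/C=C/C)[C@H]2OC(=O)C(C)C | target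

**Step count and risks**

Total step count: 15. Longest linear sequence: 15 steps (from 1 and 2 to 22).

Steps most likely to fail:

1. Step 8 (annulation). Carbopalladation may take place on the upper diene face (poor facial selectivity), or the π-allyl intermediate may lose a β-hydrogen instead of closing to the lactone. Fallback (stepwise lactone construction by acyl–oxygen closure), setting out from 8 and coming back at 13: addition of LiCH2OPMB (from Bu3SnCH2OPMB and n-BuLi) to 8 would give the tertiary allylic alcohol F1. Oxidative 1,3-transposition with pyridinium chlorochromate (C5H5NH)[CrO3Cl] (Babler–Dauben) would give the transposed enone F2, whose carbonyl sits at the future C8a. Kinetic α'-alkylation (LiN(iPr)2, then methyl bromoacetate) should place the acetate arm on the future C3a anti to the silyl ether and give the keto ester F3. Luche reduction (NaBH4, CeCl3·7H2O) anti to that arm, followed by acid-catalysed lactonisation, would give the cis-fused lactone F4. Enolisation and Eschenmoser's salt would give the Mannich base F5; N-methylation with MeI and NaHCO3-induced elimination would give the methylene lactone PMB ether F6, and DDQ would return 13.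

2. Step 10 (epoxide hydrolysis). Water may attack the secondary C8 instead of C7, the developing cation at C7 may rearrange by a hydride or ring-bond shift, or the silyl ether may be lost in the acid. Fallback (oxygen placed on the lower face and the acyloxy nucleophile brought to C8), setting out from 13 and coming back at 21: Sharpless epoxidation with D-(−)-diethyl tartrate would give the lower-face epoxy alcohol F7. Ti(OiPr)4-mediated C3-selective opening of this 2,3-epoxy alcohol by 2-methylpropanoic acid (attack at C8 with inversion) would give the C8 isobutyrate diol F8 directly. Copper/TEMPO aerobic oxidation would give the α-hydroxy aldehyde F9, Nozaki–Hiyama–Kishi reaction with 17 would give the allylic alcohol F10, and MnO2 would return 21.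

3. Step 12 (propenylation of the α,β-dihydroxy aldehyde). The aldehyde may decompose by retro-aldol cleavage or α-ketol shift before it is trapped, or the chromium reagent may be consumed by the free hydroxyls. Fallback (ketone formation at the acid oxidation level under neutral palladium catalysis), setting out from 15 and coming back at 19: TEMPO/NaOCl (cat.)/NaClO2 oxidation of the primary alcohol would give the α-hydroxy acid F11, and EDC with ethanethiol would give the S-ethyl thioester F12. Liebeskind–Srogl coupling with (E)-prop-1-enylboronic acid (Pd2(dba)3, tri(2-furyl)phosphine, Cu(O2C-2-thienyl), THF, 50 °C) would return 19.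

**Further compounds**

F1 | step 8 | (6R,7S)-6-{[tert-butyl(dimethyl)silyl]oxy}-1-{[(4-methoxybenzyl)oxy]methyl}-7-methylcyclohept-2-en-1-ol (C1 epimers) | C1C[C@@H](O[Si](C)(C)C(C)(C)C)[C@H](C)C(O)(COCc2ccc(OC)cc2)C=C1
F2 | step 8 | (4R,5R)-5-{[tert-butyl(dimethyl)silyl]oxy}-3-{[(4-methoxybenzyl)oxy]methyl}-4-methylcyclohept-2-en-1-one | C1C[C@@H](O[Si](C)(C)C(C)(C)C)[C@H](C)C(COCc2ccc(OC)cc2)=CC1=O
F3 | step 8 | methyl 2-[3-{[tert-butyl(dimethyl)silyl]oxy}-5-{[(4-methoxybenzyl)oxy]methyl}-4-methyl-7-oxocyclohept-5-en-1-yl]acetate (acetate arm trans to the silyloxy group) | COC(=O)C[C@@H]1C[C@@H](O[Si](C)(C)C(C)(C)C)[C@H](C)C(COCc2ccc(OC)cc2)=CC1=O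
F4 | step 8 | cis-fused 5-{[tert-butyl(dimethyl)silyl]oxy}-7-{[(4-methoxybenzyl)oxy]methyl}-6-methyl-3,3a,4,5,6,8a-hexahydro-2H-cyclohepta[b]furan-2-one | C1C(=O)O[C@@H]2[C@H]1C[C@@H](O[Si](C)(C)C(C)(C)C)[C@H](C)C(COCc1ccc(OC)cc1)=C2
F5 | step 8 | 3-[(dimethylamino)methyl] derivative of F4 (C3 epimers) | CN(C)CC1C(=O)O[C@@H]2[C@H]1C[C@@H](O[Si](C)(C)C(C)(C)C)[C@H](C)C(COCc1ccc(OC)cc1)=C2
F6 | step 8 | 4-methoxybenzyl ether of 13 | C=C1C(=O)O[C@@H]2[C@H]1C[C@@H](O[Si](C)(C)C(C)(C)C)[C@H](C)C(COCc1ccc(OC)cc1)=C2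
F7 | step 10 | 7,8-epoxide of 13 with the epoxide oxygen on the lower face (diastereomer of 14) | C=C1C(=O)O[C@@H]2[C@H]1C[C@@H](O[Si](C)(C)C(C)(C)C)[C@H](C)[C@@]3(CO)[C@@H]2O3
F8 | step 10 | 5-{[tert-butyl(dimethyl)silyl]oxy}-7-hydroxy-7-(hydroxymethyl)-6-methyl-3-methylidene-2-oxooctahydro-2H-cyclohepta[b]furan-8-yl 2-methylpropanoate | C=C1C(=O)O[C@@H]2[C@H]1C[C@@H](O[Si](C)(C)C(C)(C)C)[C@H](C)[C@@](O)(CO)[C@H]2OC(=O)C(C)C
F9 | step 10 | 5-{[tert-butyl(dimethyl)silyl]oxy}-7-formyl-7-hydroxy-6-methyl-3-methylidene-2-oxooctahydro-2H-cyclohepta[b]furan-8-yl 2-methylpropanoate | C=C1C(=O)O[C@@H]2[C@H]1C[C@@H](O[Si](C)(C)C(C)(C)C)[C@H](C)[C@@](O)(C=O)[C@H]2OC(=O)C(C)C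
F10 | step 10 | 5-{[tert-butyl(dimethyl)silyl]oxy}-7-hydroxy-7-[(2E)-1-hydroxybut-2-en-1-yl]-6-methyl-3-methylidene-2-oxooctahydro-2H-cyclohepta[b]furan-8-yl 2-methylpropanoate (both carbinol epimers) | C=C1C(=O)O[C@@H]2[C@H]1C[C@@H](O[Si](C)(C)C(C)(C)C)[C@H](C)[C@@](O)(C(O)/C=C/C)[C@H]2OC(=O)C(C)C
F11 | step 12 | 5-{[tert-butyl(dimethyl)silyl]oxy}-7,8-dihydroxy-6-methyl-3-methylidene-2-oxooctahydro-2H-cyclohepta[b]furan-7-carboxylic acid | C=C1C(=O)O[C@@H]2[C@H]1C[C@@H](O[Si](C)(C)C(C)(C)C)[C@H](C)[C@@](O)(C(=O)O)[C@H]2O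
F12 | step 12 | S-ethyl 5-{[tert-butyl(dimethyl)silyl]oxy}-7,8-dihydroxy-6-methyl-3-methylidene-2-oxooctahydro-2H-cyclohepta[b]furan-7-carbothioate | C=C1C(=O)O[C@@H]2[C@H]1C[C@@H](O[Si](C)(C)C(C)(C)C)[C@H](C)[C@@](O)(C(=O)SCC)[C@H]2O
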